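Target: a ten-membered carbocycle (C1–C10) trans-fused at C6–C7 to an α-methylene-γ-butyrolactone, with esters at C3 and C8 and a free C1 hydroxyl. The route rests on the Z trisubstituted C4=C5 alkene flanked by the oxygen-bearing C3 and C6, a (Z)-2-ene-1,4-diol unit that fits a seven-membered O–Si–O ring.
Late stage: C8 tiglate by Mitsunobu inversion; ten-membered ring by CrCl2-mediated allylation C7–C8 (bromomethyl butenolide onto the C8 enal); butenolide by metathesis of the C6 2-(bromomethyl)acrylate with the C7 vinyl group.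
Key disconnection: C4=C5 by ring-closing metathesis of the diisopropylsilylene ketal joining the C3 alcohol (C8–C4 fragment, isopropenyl end) and penta-1,4-dien-3-ol (C5–C7). The closure also sets C6.
C8–C4 fragment: prenol to the E C8–C1 enal, boron aldol with 3-methylbut-3-en-2-one (C1), oxazaborolidine reduction (C3).
Ring order: seven-membered dioxasilepine (temporary), then the butenolide, then the ten-membered carbocycle.

Key step: step 8

Remark (numbering): C1–C13 are the germacrane locants of the target (C1 carbinol, C3 acetate carbon, C6 lactone O-carbon, C8 tiglate carbon, C11=C13 methylene, C12 carbonyl); systematic names of open-chain compounds use their own chain locants.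
Remark (assumption, tether metathesis): the closure is taken to favour the cis-4,7-disubstituted dioxasilepine, whereas the target configuration corresponds to the trans relation between the C3 side chain and the C7 vinyl group; C3 is therefore carried as its 3R epimer and inverted in step 11.
Remark (assumption, chromium closure): the usual chair transition state with the enal residue equatorial is taken to hold in the ten-membered closure, which gives the 8S alcohol; C8 is therefore inverted during acylation in step 18.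

Step 1
Reactants: 1 3-methylbut-2-en-1-ol (prenol)
Product: 3 1-methoxy-4-{[(3-methylbut-2-en-1-yl)oxy]methyl}benzene, via sodium 3-methylbut-2-en-1-olate 2 (not isolated)
Conditions: NaH, 4-methoxybenzyl chloride, Bu4NI (cat.), THF, 0 °C to rt
Reagents that add atoms: 4-methoxybenzyl chloride, COc1ccc(CCl)cc1
Why: Williamson ether synthesis, in which the primary alkoxide displaces the benzylic chloride and no stereocentre is involved.

Step 2
Reactants: 3 1-methoxy-4-{[(3-methylbut-2-en-1-yl)oxy]methyl}benzene
Product: 4 (E)-4-[(4-methoxybenzyl)oxy]-2-methylbut-2-en-1-ol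
Conditions: SeO2 (0.5 equiv), t-BuOOH, salicylic acid (cat.), CH2Cl2, rt
Reagents that add atoms: tert-butyl hydroperoxide, CC(C)(C)OO
Why: SeO2 allylic hydroxylation (ene reaction followed by [2,3]-sigmatropic shift) attacks the methyl group trans to the chain and should give the E allylic alcohol that later becomes the E C9=C10 alkene.

Step 3
Reactants: 4 (E)-4-[(4-methoxybenzyl)oxy]-2-methylbut-2-en-1-ol
Product: 5 (E)-4-[(4-methoxybenzyl)oxy]-2-methylbut-2-enal
Conditions: MnO2 (excess), CH2Cl2, rt
Reagents that add atoms: none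
Why: Allylic alcohol oxidation on MnO2 stops at the aldehyde and should leave the E geometry and the 4-methoxybenzyl ether untouched.

Step 4
Reactants: 5 (E)-4-[(4-methoxybenzyl)oxy]-2-methylbut-2-enal; 6 3-methylbut-3-en-2-one
Product: 9 (5S,6E)-5-hydroxy-8-[(4-methoxybenzyl)oxy]-2,6-dimethylocta-1,6-dien-3-one, via enol diisopinocampheylborinate 7 (not isolated), via boron aldolate 8 (not isolated)
Conditions: 6, (+)-Ipc2BCl, Et3N, Et2O, 0 °C; 5, −78 to −20 °C; H2O2, MeOH, pH 7 buffer, 0 °C
Reagents that add atoms: none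
Why: Boron-mediated asymmetric aldol reaction of a methyl ketone (Paterson aldol), in which the enol borinate should add to the si face of the enal under control of the isopinocampheyl ligands and set C1 as S; the (+)-reagent is chosen on the model that methyl ketone enolates of the (−)-reagent attack the re face, and material of the wrong C1 configuration becomes a separable diastereomer after step 6.

Step 5
Reactants: 9 (5S,6E)-5-hydroxy-8-[(4-methoxybenzyl)oxy]-2,6-dimethylocta-1,6-dien-3-one
Product: 10 (5S,6E)-5-[(tert-butyldimethylsilyl)oxy]-8-[(4-methoxybenzyl)oxy]-2,6-dimethylocta-1,6-dien-3-one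
Conditions: TBSOTf, 2,6-lutidine, CH2Cl2, −78 °C
Reagents that add atoms: tert-butyldimethylsilyl triflate, CC(C)(C)[Si](C)(C)OS(=O)(=O)C(F)(F)F
Why: Silyl ether formation with a hindered base at low temperature protects the C1 hydroxyl before it can add to the enone (oxa-Michael) or undergo retro-aldol cleavage.

Step 6
Reactants: 10 (5S,6E)-5-[(tert-butyldimethylsilyl)oxy]-8-[(4-methoxybenzyl)oxy]-2,6-dimethylocta-1,6-dien-3-one
Product: 12 (3R,5S,6E)-5-[(tert-butyldimethylsilyl)oxy]-8-[(4-methoxybenzyl)oxy]-2,6-dimethylocta-1,6-dien-3-ol, via catechol borate 11 (not isolated)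
Conditions: (S)-1-methyl-3,3-diphenyltetrahydro-1H,3H-pyrrolo[1,2-c][1,3,2]oxazaborole [(S)-Me-CBS, 0.2 equiv], catecholborane, toluene, −78 °C; MeOH, then 1 M NaOH wash
Reagents that add atoms: none
Why: Corey–Bakshi–Shibata reduction, in which the isopropenyl group acts as the large substituent so that the (S)-catalyst should give the 3R alcohol (1,3-syn to C1), the C3 epimer that the key step needs, with the catalyst and not the non-chelating silyl ether deciding the face.

Step 7
Reactants: 12 (3R,5S,6E)-5-[(tert-butyldimethylsilyl)oxy]-8-[(4-methoxybenzyl)oxy]-2,6-dimethylocta-1,6-dien-3-ol; 13 penta-1,4-dien-3-ol; 14 dichlorodiisopropylsilane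
Product: 16 diisopropyl(penta-1,4-dien-3-yloxy)silyl ether of 12 at the C3 oxygen (mixed silaketal), via chlorosilane 15 (not isolated)
Conditions: 14 (3 equiv), imidazole, CH2Cl2, 0 °C; excess 14 removed in vacuo; 13 (2 equiv), imidazole, CH2Cl2, rt
Reagents that add atoms: none
Why: Stepwise silylation of two alcohols by a dichlorosilane, in which the hindered secondary alcohol reacts once with the excess dichlorosilane and the remaining Si–Cl bond is then displaced by the divinylcarbinol, so that the unsymmetrical silaketal should form without the symmetrical ones.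

Step 8
Reactants: 16 diisopropyl(penta-1,4-dien-3-yloxy)silyl ether of 12 (mixed silaketal)
Product: 17 (4R,7S)-4-{(2S,3E)-2-[(tert-butyldimethylsilyl)oxy]-5-[(4-methoxybenzyl)oxy]-3-methylpent-3-en-1-yl}-2,2-diisopropyl-5-methyl-7-vinyl-4,7-dihydro-1,3,2-dioxasilepine (cis, Z C4=C5)
Conditions: second-generation Grubbs catalyst (10 mol %), toluene (0.005 M), 80 °C, argon sparge
Reagents that add atoms: none
Why: Ring-closing metathesis of a temporary silicon tether, the known reaction type of mixed silaketals that carry a divinylcarbinol unit: the ruthenium benzylidene exchanges onto one of the two monosubstituted vinyl groups, the resulting alkylidene adds to the 1,1-disubstituted C4 alkene in a [2+2] step to a ruthenacyclobutane, and cycloreversion releases the ring and a ruthenium methylidene that carries the cycle on with loss of ethene. The ring closed is the seven-membered 4,7-dihydro-1,3,2-dioxasilepine (O–Si–O–C3–C4=C5–C6), formed by metathesis across C4=C5, and because a trans alkene cannot exist in a ring of this size the Z geometry of the trisubstituted C4=C5 bond is fixed. The new stereocentre C6 arises from the choice between the two diastereotopic vinyl groups and is controlled by C3: in the chair-like seven-membered transition state the C3 side chain and the spectator vinyl group should both sit pseudo-equatorial, which leads to the cis-4,7-disubstituted silaketal, and with the 3R alcohol this cis product carries C6 in the configuration of the target. Loading of the carbene on either vinyl group is reversible, so the outcome is decided in the ring-closing step and not in the loading step. The step needs group selectivity (secured by C3), chemoselectivity (the trisubstituted C9=C10 allylic ether is too hindered to react, two vinyl groups on one carbon cannot close onto each other, and high dilution holds back cross-metathesis) and Z selectivity (secured by the ring size).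

Step 9
Reactants: 17 cis-dioxasilepine
Product: 18 (3S,4Z,6R,8S,9E)-8-[(tert-butyldimethylsilyl)oxy]-11-[(4-methoxybenzyl)oxy]-5,9-dimethylundeca-1,4,9-triene-3,6-diol (free C6 and C3 hydroxyls)
Conditions: HF·pyridine, pyridine, THF, 0 °C
Reagents that add atoms: none
Why: Fluoride-mediated cleavage of the dialkoxysilane, whose silicon bears two oxygen atoms and is more electrophilic than that of the trialkylsilyl ether, so that buffered HF should remove the tether and leave the C1 silyl ether in place.

Step 10
Reactants: 18 C3,C6-diol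
Product: 19 (3S,4Z,6R,8S,9E)-8-[(tert-butyldimethylsilyl)oxy]-11-[(4-methoxybenzyl)oxy]-5,9-dimethyl-3-[(triethylsilyl)oxy]undeca-1,4,9-trien-6-ol (C6 triethylsilyl ether, free C3 hydroxyl)
Conditions: TESCl (1.05 equiv), imidazole, CH2Cl2, −78 to −40 °C
Reagents that add atoms: chlorotriethylsilane, CC[Si](Cl)(CC)CC
Why: Regioselective silylation of the less hindered hydroxyl, since the C6 hydroxyl is flanked by two unsubstituted sp2 CH groups whereas the C3 hydroxyl lies next to the methyl-bearing C4 and the branched C2–C1 chain.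

Step 11
Reactants: 19 C6 triethylsilyl ether with free C3 hydroxyl
Product: 20 (3S,4Z,6S,8S,9E)-8-[(tert-butyldimethylsilyl)oxy]-11-[(4-methoxybenzyl)oxy]-5,9-dimethyl-3-[(triethylsilyl)oxy]undeca-1,4,9-trien-6-yl acetate (C3 acetate, 3S)
Conditions: PPh3, AcOH, DIAD, toluene, −20 to 0 °C
Reagents that add atoms: acetic acid, CC(=O)O
Why: Mitsunobu esterification, in which acetate displaces the oxyphosphonium group at C3 by SN2 with inversion and so turns 3R into the 3S acetate of the target, the nonpolar solvent and low temperature disfavouring the SN2' path.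

Step 12
Reactants: 20 C3 acetate with C6 triethylsilyl ether
Product: 21 (3S,4Z,6S,8S,9E)-8-[(tert-butyldimethylsilyl)oxy]-3-hydroxy-11-[(4-methoxybenzyl)oxy]-5,9-dimethylundeca-1,4,9-trien-6-yl acetate (free C6 hydroxyl)
Conditions: HF·pyridine, pyridine, THF, 0 °C
Reagents that add atoms: none
Why: Selective desilylation, in which the triethylsilyl ether is cleaved far faster than the bulkier tert-butyldimethylsilyl ether and the buffered medium avoids acetyl migration and ionisation of the doubly allylic alcohol.

Step 13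
Reactants: 21 C6 alcohol; 22 2-(bromomethyl)acrylic acid
Product: 23 (3S,4Z,6S,8S,9E)-6-acetoxy-8-[(tert-butyldimethylsilyl)oxy]-11-[(4-methoxybenzyl)oxy]-5,9-dimethylundeca-1,4,9-trien-3-yl 2-(bromomethyl)acrylate
Conditions: DCC, DMAP (0.1 equiv), CH2Cl2, −20 to 0 °C
Reagents that add atoms: none
Why: Steglich esterification, in which the carbodiimide-activated acid acylates the C6 hydroxyl with retention while low temperature and only catalytic DMAP keep the allylic bromide intact.

Step 14
Reactants: 23 C6 2-(bromomethyl)acrylate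
Product: 24 (5R)-3-(bromomethyl)-5-{(1Z,3S,5S,6E)-3-acetoxy-5-[(tert-butyldimethylsilyl)oxy]-8-[(4-methoxybenzyl)oxy]-2,6-dimethylocta-1,6-dien-1-yl}furan-2(5H)-one
Conditions: second-generation Grubbs catalyst (10 mol %), CH2Cl2 (0.005 M), 40 °C
Reagents that add atoms: none
Why: Ring-closing metathesis of an allylic 2-substituted acrylate to an α-substituted butenolide, in which the carbene forms on the C7 vinyl group and closes onto the acrylate methylene to give the five-membered ring with C7=C11 while C6 and the other stereocentres are not touched.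

Step 15
Reactants: 24 bromomethyl butenolide with C8 4-methoxybenzyl ether
Product: 25 (5R)-3-(bromomethyl)-5-{(1Z,3S,5S,6E)-3-acetoxy-5-[(tert-butyldimethylsilyl)oxy]-8-hydroxy-2,6-dimethylocta-1,6-dien-1-yl}furan-2(5H)-one
Conditions: DDQ, CH2Cl2, pH 7 phosphate buffer, 0 °C
Reagents that add atoms: none
Why: Oxidative cleavage of the 4-methoxybenzyl ether by hydride abstraction and hydrolysis of the oxocarbenium ion, with buffering to protect the base-sensitive γ-position (C6) of the butenolide.

Step 16
Reactants: 25 C8 allylic alcohol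
Product: 26 (5R)-3-(bromomethyl)-5-{(1Z,3S,5S,6E)-3-acetoxy-5-[(tert-butyldimethylsilyl)oxy]-2,6-dimethyl-8-oxoocta-1,6-dien-1-yl}furan-2(5H)-one (C8 enal)
Conditions: MnO2, CH2Cl2, rt
Reagents that add atoms: none
Why: Allylic alcohol oxidation under neutral conditions should give the E enal without touching the allylic bromide or isomerising C9=C10.

Step 17
Reactants: 26 bromomethyl butenolide enal
Product: 29 ten-membered α-methylene lactone with 3-acetate 1-silyl ether 8-hydroxyl (C8 S), via allylchromium dichloride 27 (not isolated), via chromium alkoxide 28 (not isolated)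
Conditions: CrCl2 (8 equiv), THF (0.003 M, slow addition of 26), rt; aqueous NH4Cl
Reagents that add atoms: none
Why: Intramolecular Nozaki–Hiyama allylation, in which two equivalents of divalent chromium turn the allylic bromide into an allylchromium species that adds through C7 to the aldehyde in a closed six-membered transition state and closes the ten-membered ring with the exocyclic C11=C13 methylene; the C7–C8 bond should form on the butenolide face opposite to the C5 substituent at C6 (trans-fused lactone, C7 as in the target), and with the ring-fixed allyl geometry and the enal residue equatorial the chair gives the anti relation between C6 and the C8 hydroxyl, that is the 8S alcohol, the C8 epimer that step 18 inverts.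

Step 18
Reactants: 29 ten-membered 8S alcohol; 30 (E)-2-methylbut-2-enoic acid (tiglic acid)
Product: 31 C1 tert-butyldimethylsilyl ether of the target (C8 R tiglate)
Conditions: PPh3, DIAD, toluene, 0 °C to rt
Reagents that add atoms: none
Why: Mitsunobu esterification, in which tiglate displaces the oxyphosphonium group by SN2 and so inverts C8 from S to R while installing the ester in one operation, the fully substituted C10 end of the allyl system being too hindered for the SN2' path.

Step 19
Reactants: 31 C1 silyl ether of the target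
Product: 32 target, (1S,3S,6R,7S,8R,4Z,9E)-3-acetoxy-1-hydroxy-8-[(E)-2-methylbut-2-enoyloxy]germacra-4,9,11(13)-trien-12,6-olide
Conditions: HF·pyridine, THF, 0 °C to rt
Reagents that add atoms: none
Why: Fluoride-mediated desilylation of the secondary silyl ether under mildly acidic conditions should free the C1 hydroxyl without acyl migration, ester cleavage or attack on the α-methylene lactone.

Compound list
1 | 3-methylbut-2-en-1-ol (prenol) | CC(C)=CCO | starting material
2 | sodium 3-methylbut-2-en-1-olate | CC(C)=CC[O-].[Na+] | intermediate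
3 | 1-methoxy-4-{[(3-methylbut-2-en-1-yl)oxy]methyl}benzene (prenyl 4-methoxybenzyl ether) | COc1ccc(COCC=C(C)C)cc1 | intermediate
4 | (E)-4-[(4-methoxybenzyl)oxy]-2-methylbut-2-en-1-ol | OC/C(C)=C/COCc1ccc(OC)cc1 | intermediate
5 | (E)-4-[(4-methoxybenzyl)oxy]-2-methylbut-2-enal (C8–C1 enal) | O=C/C(C)=C/COCc1ccc(OC)cc1 | intermediate
6 | 3-methylbut-3-en-2-one | CC(=O)C(C)=C | starting material
7 | [(3-methylbuta-1,3-dien-2-yl)oxy]bis[(1S,2R,3S,5S)-2,6,6-trimethylbicyclo[3.1.1]hept-3-yl]borane (enol diisopinocampheylborinate of 6) | C=C(C)C(=C)OB([C@H]1C[C@H]2C[C@@H]([C@@H]1C)C2(C)C)[C@H]1C[C@H]2C[C@@H]([C@@H]1C)C2(C)C | intermediate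
8 | O-bis[(1S,2R,3S,5S)-isopinocampheyl]boryl ether of aldol 9 (boron aldolate, C1 S) | C=C(C)C(=O)C[C@H](OB([C@H]1C[C@H]2C[C@@H]([C@@H]1C)C2(C)C)[C@H]1C[C@H]2C[C@@H]([C@@H]1C)C2(C)C)/C(C)=C/COCc1ccc(OC)cc1 | intermediate
9 | (5S,6E)-5-hydroxy-8-[(4-methoxybenzyl)oxy]-2,6-dimethylocta-1,6-dien-3-one (C1 S) | C=C(C)C(=O)C[C@H](O)/C(C)=C/COCc1ccc(OC)cc1 | intermediate
10 | (5S,6E)-5-[(tert-butyldimethylsilyl)oxy]-8-[(4-methoxybenzyl)oxy]-2,6-dimethylocta-1,6-dien-3-one | C=C(C)C(=O)C[C@H](O[Si](C)(C)C(C)(C)C)/C(C)=C/COCc1ccc(OC)cc1 | intermediate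
11 | 2-{[(3R,5S,6E)-5-[(tert-butyldimethylsilyl)oxy]-8-[(4-methoxybenzyl)oxy]-2,6-dimethylocta-1,6-dien-3-yl]oxy}-1,3,2-benzodioxaborole (catechol borate of 12) | C=C(C)[C@H](OB1Oc2ccccc2O1)C[C@H](O[Si](C)(C)C(C)(C)C)/C(C)=C/COCc1ccc(OC)cc1 | intermediate
12 | (3R,5S,6E)-5-[(tert-butyldimethylsilyl)oxy]-8-[(4-methoxybenzyl)oxy]-2,6-dimethylocta-1,6-dien-3-ol (C3 R, C1 S, 1,3-syn) | C=C(C)[C@H](O)C[C@H](O[Si](C)(C)C(C)(C)C)/C(C)=C/COCc1ccc(OC)cc1 | intermediate
13 | penta-1,4-dien-3-ol | C=CC(O)C=C | starting material
14 | dichlorodiisopropylsilane | CC(C)[Si](Cl)(Cl)C(C)C | starting material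
15 | chloro(diisopropyl)silyl ether of 12 at the C3 oxygen | C=C(C)[C@H](O[Si](Cl)(C(C)C)C(C)C)C[C@H](O[Si](C)(C)C(C)(C)C)/C(C)=C/COCc1ccc(OC)cc1 | intermediate
16 | diisopropyl(penta-1,4-dien-3-yloxy)silyl ether of 12 at the C3 oxygen (mixed silaketal, C3 R) | C=C(C)[C@H](O[Si](C(C)C)(C(C)C)OC(C=C)C=C)C[C@H](O[Si](C)(C)C(C)(C)C)/C(C)=C/COCc1ccc(OC)cc1 | intermediate
17 | (4R,7S)-4-{(2S,3E)-2-[(tert-butyldimethylsilyl)oxy]-5-[(4-methoxybenzyl)oxy]-3-methylpent-3-en-1-yl}-2,2-diisopropyl-5-methyl-7-vinyl-4,7-dihydro-1,3,2-dioxasilepine (cis; Z C4=C5; C3 R; C6 as in the target) | C=C[C@@H]1O[Si](C(C)C)(C(C)C)O[C@H](C[C@H](O[Si](C)(C)C(C)(C)C)/C(C)=C/COCc2ccc(OC)cc2)/C(C)=C\1 | intermediate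
18 | (3S,4Z,6R,8S,9E)-8-[(tert-butyldimethylsilyl)oxy]-11-[(4-methoxybenzyl)oxy]-5,9-dimethylundeca-1,4,9-triene-3,6-diol (free C6 and C3 hydroxyls) | C=C[C@H](O)/C=C(/C)[C@H](O)C[C@H](O[Si](C)(C)C(C)(C)C)/C(C)=C/COCc1ccc(OC)cc1 | intermediate
19 | (3S,4Z,6R,8S,9E)-8-[(tert-butyldimethylsilyl)oxy]-11-[(4-methoxybenzyl)oxy]-5,9-dimethyl-3-[(triethylsilyl)oxy]undeca-1,4,9-trien-6-ol (C6 triethylsilyl ether, free C3 hydroxyl) | C=C[C@H](O[Si](CC)(CC)CC)/C=C(/C)[C@H](O)C[C@H](O[Si](C)(C)C(C)(C)C)/C(C)=C/COCc1ccc(OC)cc1 | intermediate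
20 | (3S,4Z,6S,8S,9E)-8-[(tert-butyldimethylsilyl)oxy]-11-[(4-methoxybenzyl)oxy]-5,9-dimethyl-3-[(triethylsilyl)oxy]undeca-1,4,9-trien-6-yl acetate (C3 S acetate) | C=C[C@H](O[Si](CC)(CC)CC)/C=C(/C)[C@@H](OC(C)=O)C[C@H](O[Si](C)(C)C(C)(C)C)/C(C)=C/COCc1ccc(OC)cc1 | intermediate
21 | (3S,4Z,6S,8S,9E)-8-[(tert-butyldimethylsilyl)oxy]-3-hydroxy-11-[(4-methoxybenzyl)oxy]-5,9-dimethylundeca-1,4,9-trien-6-yl acetate (free C6 hydroxyl) | C=C[C@H](O)/C=C(/C)[C@@H](OC(C)=O)C[C@H](O[Si](C)(C)C(C)(C)C)/C(C)=C/COCc1ccc(OC)cc1 | intermediate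
22 | 2-(bromomethyl)acrylic acid | C=C(CBr)C(=O)O | starting material
23 | (3S,4Z,6S,8S,9E)-6-acetoxy-8-[(tert-butyldimethylsilyl)oxy]-11-[(4-methoxybenzyl)oxy]-5,9-dimethylundeca-1,4,9-trien-3-yl 2-(bromomethyl)acrylate | C=C[C@H](OC(=O)C(=C)CBr)/C=C(/C)[C@@H](OC(C)=O)C[C@H](O[Si](C)(C)C(C)(C)C)/C(C)=C/COCc1ccc(OC)cc1 | intermediate
24 | (5R)-3-(bromomethyl)-5-{(1Z,3S,5S,6E)-3-acetoxy-5-[(tert-butyldimethylsilyl)oxy]-8-[(4-methoxybenzyl)oxy]-2,6-dimethylocta-1,6-dien-1-yl}furan-2(5H)-one | BrCC1=C[C@@H](/C=C(/C)[C@@H](OC(C)=O)C[C@H](O[Si](C)(C)C(C)(C)C)/C(C)=C/COCc2ccc(OC)cc2)OC1=O | intermediate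
25 | (5R)-3-(bromomethyl)-5-{(1Z,3S,5S,6E)-3-acetoxy-5-[(tert-butyldimethylsilyl)oxy]-8-hydroxy-2,6-dimethylocta-1,6-dien-1-yl}furan-2(5H)-one | BrCC1=C[C@@H](/C=C(/C)[C@@H](OC(C)=O)C[C@H](O[Si](C)(C)C(C)(C)C)/C(C)=C/CO)OC1=O | intermediate
26 | (5R)-3-(bromomethyl)-5-{(1Z,3S,5S,6E)-3-acetoxy-5-[(tert-butyldimethylsilyl)oxy]-2,6-dimethyl-8-oxoocta-1,6-dien-1-yl}furan-2(5H)-one (C8 enal) | BrCC1=C[C@@H](/C=C(/C)[C@@H](OC(C)=O)C[C@H](O[Si](C)(C)C(C)(C)C)/C(C)=C/C=O)OC1=O | intermediate
27 | allylchromium dichloride derived from 26 (CrCl2 on C13 in place of bromine) | Cl[Cr](Cl)CC1=C[C@@H](/C=C(/C)[C@@H](OC(C)=O)C[C@H](O[Si](C)(C)C(C)(C)C)/C(C)=C/C=O)OC1=O | intermediate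
28 | chromium dichloride alkoxide of 29 (C8–O–CrCl2) | C=C1C(=O)O[C@@H]2/C=C(/C)[C@@H](OC(C)=O)C[C@H](O[Si](C)(C)C(C)(C)C)/C(C)=C/[C@H](O[Cr](Cl)Cl)[C@@H]12 | intermediate
29 | ten-membered α-methylene lactone (germacra-4Z,9E,11(13)-trien-12,6-olide skeleton) with 3-acetate, 1-tert-butyldimethylsilyl ether and 8-hydroxyl: C1 S, C3 S, C6 R, C7 as in the target (trans-fused), C8 S (8-epimer) | C=C1C(=O)O[C@@H]2/C=C(/C)[C@@H](OC(C)=O)C[C@H](O[Si](C)(C)C(C)(C)C)/C(C)=C/[C@H](O)[C@@H]12 | intermediate
30 | (E)-2-methylbut-2-enoic acid (tiglic acid) | C/C=C(\C)C(=O)O | starting material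
31 | C1 tert-butyldimethylsilyl ether of the target (C8 R tiglate) | C=C1C(=O)O[C@@H]2/C=C(/C)[C@@H](OC(C)=O)C[C@H](O[Si](C)(C)C(C)(C)C)/C(C)=C/[C@@H](OC(=O)/C(C)=C/C)[C@@H]12 | intermediate
32 | (1S,3S,6R,7S,8R,4Z,9E)-3-acetoxy-1-hydroxy-8-[(E)-2-methylbut-2-enoyloxy]germacra-4,9,11(13)-trien-12,6-olide | C=C1C(=O)O[C@@H]2/C=C(/C)[C@@H](OC(C)=O)C[C@H](O)/C(C)=C/[C@@H](OC(=O)/C(C)=C/C)[C@@H]12 | target

Total step count: 19 steps.
Longest linear sequence: 19 steps (1 to 32); 6, 13, 14, 22 and 30 enter as purchased building blocks.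

Steps most likely to fail

Step 8. The catalyst may not discriminate well enough between the two diastereotopic vinyl groups when it has to close onto the hindered 1,1-disubstituted alkene, so that C6 forms as a mixture, or vinyl–vinyl cross-metathesis may outrun the closure. The fallback sets C6 by reagent instead of by induction. It sets out from 12, which is converted into chlorosilane 15 as in step 7 and then treated with the enantiopure alcohol (R)-5-(trimethylsilyl)pent-1-en-4-yn-3-ol F1 (an additional starting material in which one vinyl group of the carbinol is replaced by a silyl-capped alkyne) and imidazole to give the mixed silaketal F2. Ring-closing metathesis with the same ruthenium catalyst, for which only one vinyl group is now available and the silylalkyne is a spectator, gives the alkynyl dioxasilepine F3. K2CO3 in MeOH at 0 °C removes the C-silyl group to give the terminal alkyne F4, and semihydrogenation (H2, Pd/CaCO3 poisoned with Pb(OAc)2, quinoline, EtOAc) converts the alkyne into the vinyl group, which comes back to the route at 17.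

Step 17. The ten-membered transition state may force the enal residue into the axial position of the chair and so reverse the face of the aldehyde that is attacked, which would deliver the other C8 epimer. The fallback replaces inversion by acylation with retention. It sets out from 26, and the 8R alcohol F5 obtained under the conditions of step 17 is esterified directly with (E)-2-methylbut-2-enoyl chloride, pyridine and DMAP in CH2Cl2 at 0 °C, which comes back to the route at 31 and makes step 18 unnecessary.

Step 18. Elimination toward C7 or allylic transposition may take over from SN2 substitution at the hindered ring carbon C8. The fallback corrects C8 by oxidation and reduction instead of displacement. It sets out from 29, which is oxidised with Dess–Martin periodinane and NaHCO3 in CH2Cl2 to the C8 enone F6 (buffered and kept cold because C7–H is activated). Catalyst-controlled reduction with the (R)-enantiomer of the oxazaborolidine used in step 6 and catecholborane, the alkenyl residue acting as the large group, should give the 8R alcohol F5. Acylation with (E)-2-methylbut-2-enoyl chloride, pyridine and DMAP comes back to the route at 31.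

Further compounds
F1 | step 8 | (R)-5-(trimethylsilyl)pent-1-en-4-yn-3-ol | O[C@H](C=C)C#C[Si](C)(C)C
F2 | step 8 | diisopropylsilyl ketal of 12 (C3 oxygen) and F1 | C=C(C)[C@H](O[Si](C(C)C)(C(C)C)O[C@H](C=C)C#C[Si](C)(C)C)C[C@H](O[Si](C)(C)C(C)(C)C)/C(C)=C/COCc1ccc(OC)cc1
F3 | step 8 | cis-dioxasilepine as 17 with a (trimethylsilyl)ethynyl group at C6 in place of vinyl | C[Si](C)(C)C#C[C@@H]1O[Si](C(C)C)(C(C)C)O[C@H](C[C@H](O[Si](C)(C)C(C)(C)C)/C(C)=C/COCc2ccc(OC)cc2)/C(C)=C\1
F4 | step 8 | cis-dioxasilepine as 17 with an ethynyl group at C6 in place of vinyl | C#C[C@@H]1O[Si](C(C)C)(C(C)C)O[C@H](C[C@H](O[Si](C)(C)C(C)(C)C)/C(C)=C/COCc2ccc(OC)cc2)/C(C)=C\1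
F5 | step 17 | 8R alcohol, the C8 epimer of 29 | C=C1C(=O)O[C@@H]2/C=C(/C)[C@@H](OC(C)=O)C[C@H](O[Si](C)(C)C(C)(C)C)/C(C)=C/[C@@H](O)[C@@H]12
F6 | step 18 | C8 ketone (enone) derived from 29 | C=C1C(=O)O[C@@H]2/C=C(/C)[C@@H](OC(C)=O)C[C@H](O[Si](C)(C)C(C)(C)C)/C(C)=C/C(=O)[C@@H]12
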